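The cyclohexene ring is disconnected at C2–C3. C2 is the β-carbon of the C1=C2 enoate and C3 an oxygenated carbon, so both are inherently electrophilic. Turning C2 into an alkenyl-metal nucleophile that attacks a C3 aldehyde closes the six-membered ring and creates the C3 carbinol in one operation, while the C4–O stereocentre held in a trans-dioxolane steers the facial course. The cyclisation substrate is a D-threitol-derived acetonide bearing the C3 aldehyde at one end and an (E)-β-triflyloxy acrylate at the other. After ring closure, the three different esters are introduced one at a time, each on a single free or regiochemically defined hydroxyl.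

Key step: step 8

Remark: shikimate numbering is used for the ring and its acyclic precursors (C1 bears CO2Me, C2 is the vinylic CH, C3–C5 bear oxygen, C6 is CH2); the E/Z outcome of the Wittig step is immaterial because that alkene is hydrogenated.

Step 1
Reactants: 1 (4R,5R)-2,2-dimethyl-1,3-dioxolane-4,5-dimethanol (2,3-O-isopropylidene-D-threitol)
Product: 3 [(4R,5R)-5-(tert-butyldimethylsilyloxymethyl)-2,2-dimethyl-1,3-dioxolan-4-yl]methanol, via monosodium alkoxide 2 (not isolated)
Conditions: NaH (1.0 equiv), THF, 0 °C to rt; then TBSCl (1.0 equiv), rt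
Reagents that add atoms: tert-butyldimethylsilyl chloride, CC(C)(C)[Si](C)(C)Cl
Why: Monosilylation of a C2-symmetric diol through its sparingly soluble monoalkoxide (O-silylation); the two hydroxyls are equivalent, so there is no regiochemical issue and no stereocentre is touched.

Step 2
Reactants: 3 [(4R,5R)-5-(tert-butyldimethylsilyloxymethyl)-2,2-dimethyl-1,3-dioxolan-4-yl]methanol; 4 methyl (triphenylphosphoranylidene)acetate
Product: 6 methyl (E)-3-[(4R,5R)-5-(tert-butyldimethylsilyloxymethyl)-2,2-dimethyl-1,3-dioxolan-4-yl]prop-2-enoate, via aldehyde 5 (not isolated)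
Conditions: (COCl)2, DMSO, CH2Cl2, −78 °C; Et3N, −78 to 0 °C; then 4, 0 °C to rt
Reagents that add atoms: methyl (triphenylphosphoranylidene)acetate (compound 4), COC(=O)C=P(c1ccccc1)(c1ccccc1)c1ccccc1
Why: Swern oxidation followed in the same flask by Wittig olefination with a stabilised ylide avoids handling the α-alkoxy aldehyde, whose trans-dioxolane configuration is in any case the thermodynamically preferred one.

Step 3
Reactants: 6 methyl (E)-3-[(4R,5R)-5-(tert-butyldimethylsilyloxymethyl)-2,2-dimethyl-1,3-dioxolan-4-yl]prop-2-enoate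
Product: 7 methyl 3-[(4R,5R)-5-(tert-butyldimethylsilyloxymethyl)-2,2-dimethyl-1,3-dioxolan-4-yl]propanoate
Conditions: H2 (1 atm), Pd/C (10 wt % Pd), EtOAc, rt
Reagents that add atoms: none
Why: Heterogeneous catalytic hydrogenation of the conjugated alkene; silyl ether, acetonide and ester are inert and no stereocentre is created.

Step 4
Reactants: 7 methyl 3-[(4R,5R)-5-(tert-butyldimethylsilyloxymethyl)-2,2-dimethyl-1,3-dioxolan-4-yl]propanoate
Product: 9 methyl 2-formyl-3-[(4R,5R)-5-(tert-butyldimethylsilyloxymethyl)-2,2-dimethyl-1,3-dioxolan-4-yl]propanoate, via lithium ester enolate 8 (not isolated)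
Conditions: LiN(iPr)2 (1.2 equiv), THF, −78 °C; HCO2Me, −78 to 0 °C; aq. NH4Cl
Reagents that add atoms: methyl formate, COC=O
Why: Crossed Claisen condensation (α-formylation) of the ester enolate with non-enolisable methyl formate, which installs C2; the ring oxygen sits γ to the enolate carbon, so β-elimination is impossible, and the new α-centre disappears in step 5.

Step 5
Reactants: 9 methyl 2-formyl-3-[(4R,5R)-5-(tert-butyldimethylsilyloxymethyl)-2,2-dimethyl-1,3-dioxolan-4-yl]propanoate
Product: 10 methyl (E)-2-{[(4R,5R)-5-(tert-butyldimethylsilyloxymethyl)-2,2-dimethyl-1,3-dioxolan-4-yl]methyl}-3-(trifluoromethanesulfonyloxy)prop-2-enoate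
Conditions: Tf2O (1.2 equiv), iPr2NEt (1.5 equiv), CH2Cl2, −78 °C
Reagents that add atoms: trifluoromethanesulfonic anhydride, O=S(=O)(OS(=O)(=O)C(F)(F)F)C(F)(F)F
Why: O-Sulfonylation of the ammonium enolate of a 1,3-dicarbonyl compound; with no chelating metal the enolate should react from its extended form, placing the triflate trans to the ester and cis to the C6 methylene (E), as in amine-mediated E-selective enol sulfonylation of α-formyl esters, and any Z isomer would be removed by chromatography.

Step 6
Reactants: 10 methyl (E)-2-{[(4R,5R)-5-(tert-butyldimethylsilyloxymethyl)-2,2-dimethyl-1,3-dioxolan-4-yl]methyl}-3-(trifluoromethanesulfonyloxy)prop-2-enoate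
Product: 11 methyl (E)-2-{[(4R,5R)-5-(hydroxymethyl)-2,2-dimethyl-1,3-dioxolan-4-yl]methyl}-3-(trifluoromethanesulfonyloxy)prop-2-enoate
Conditions: HF·pyridine, pyridine, THF, 0 °C to rt
Reagents that add atoms: none
Why: Fluoride-mediated cleavage of the primary silyl ether under buffered acidic conditions, chosen over basic fluoride sources so that neither fluoride nor the freed alkoxide attacks the electrophilic β-triflyloxy acrylate; the acetonide tolerates buffered HF·pyridine.

Step 7
Reactants: 11 methyl (E)-2-{[(4R,5R)-5-(hydroxymethyl)-2,2-dimethyl-1,3-dioxolan-4-yl]methyl}-3-(trifluoromethanesulfonyloxy)prop-2-enoate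
Product: 12 methyl (E)-2-{[(4R,5S)-5-formyl-2,2-dimethyl-1,3-dioxolan-4-yl]methyl}-3-(trifluoromethanesulfonyloxy)prop-2-enoate
Conditions: Dess–Martin periodinane, CH2Cl2, 0 °C to rt
Reagents that add atoms: none
Why: Dess–Martin oxidation of the primary alcohol under near-neutral, non-nucleophilic conditions leaves the enol triflate, ester and acetal intact; the trans-disposed aldehyde is the stable epimer and would be used at once.

Step 8
Reactants: 12 methyl (E)-2-{[(4R,5S)-5-formyl-2,2-dimethyl-1,3-dioxolan-4-yl]methyl}-3-(trifluoromethanesulfonyloxy)prop-2-enoate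
Product: 14 methyl 4,5-O-isopropylidene shikimate (C3 hydroxyl free; acetonide trans-fused), via alkenylchromium species 13 (not isolated)
Conditions: CrCl2 (6 equiv), NiCl2 (2 mol %), degassed DMF, 0.01 M, slow addition of 12, rt
Reagents that add atoms: none
Why: NiCl2 is reduced by CrCl2 (divalent chromium) to zerovalent nickel, which inserts into the C2–OTf bond with retention of the alkene geometry; transmetalation to trivalent chromium gives alkenylchromium species 13, whose now nucleophilic C2 adds to the C3 aldehyde carbon, and aqueous work-up frees the alcohol. The closest known reaction type is the intramolecular Nozaki–Hiyama–Kishi coupling of alkenyl triflates or iodides with aldehydes to give cyclic allylic alcohols. The six-membered ring C1–C6 closes in a 6-exo-trig mode, which is possible only because the E triflate holds the metal on the same side of C1=C2 as the C6 tether. The new C3 stereocentre is controlled by C4: in the forming half-chair the equatorial C4–O bond of the trans-fused dioxolane lies antiperiplanar to the incipient C2–C3 bond (polar Felkin–Anh arrangement), the aldehyde hydrogen sits beside the small C4–H and the carbonyl oxygen is pseudoaxial, so the hydroxyl should emerge cis to the C4 oxygen. The step needs facial selectivity at C3 and ring closure in preference to intermolecular coupling; the first is secured by the rigid trans-dioxolane, the second by the triflate geometry together with high dilution and low nickel loading, while the weakly basic organochromium reagent leaves the methyl ester, the acetal and the enolisable alkoxy aldehyde alone.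

Step 9
Reactants: 14 methyl 4,5-O-isopropylidene shikimate
Product: 15 methyl 3,4-O-isopropylidene shikimate (C5 hydroxyl free; acetonide cis-fused)
Conditions: TsOH·H2O (5 mol %), acetone, rt
Reagents that add atoms: none
Why: Acid-catalysed acetal migration under thermodynamic control: the strained trans-fused dioxolane opens and the cis C3 hydroxyl recloses it as the cis-fused 3,4-acetonide, the isomer that equilibrating acetonisation of methyl shikimate favours; no stereocentre is touched.

Step 10
Reactants: 15 methyl 3,4-O-isopropylidene shikimate; 16 (R)-2-methylbutanoic acid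
Product: 17 methyl 3,4-O-isopropylidene-5-O-[(2R)-2-methylbutanoyl]shikimate
Conditions: DCC, DMAP (cat.), CH2Cl2, 0 °C to rt
Reagents that add atoms: (R)-2-methylbutanoic acid (compound 16), CC[C@@H](C)C(=O)O
Why: Steglich esterification of the only free hydroxyl (C5–OH), so no regioselectivity is required; the unactivated α-alkyl stereocentre of the acid should not epimerise under carbodiimide activation at this temperature.

Step 11
Reactants: 17 methyl 3,4-O-isopropylidene-5-O-[(2R)-2-methylbutanoyl]shikimate
Product: 18 methyl 5-O-[(2R)-2-methylbutanoyl]shikimate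
Conditions: TFA/H2O (4:1), 0 °C
Reagents that add atoms: none
Why: Acid hydrolysis of the cis-fused acetonide; the esters survive cold aqueous acid, and acyl migration from O5 to the trans-disposed O4 is slow under acidic conditions.

Step 12
Reactants: 18 methyl 5-O-[(2R)-2-methylbutanoyl]shikimate
Product: 20 methyl 3-O-acetyl-5-O-[(2R)-2-methylbutanoyl]shikimate, via cyclic orthoacetate 19 (not isolated)
Conditions: MeC(OMe)3, CSA (cat.), CH2Cl2, rt; then AcOH/H2O (4:1), rt
Reagents that add atoms: trimethyl orthoacetate, COC(C)(OC)OC; water, O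
Why: Orthoester exchange onto the cis-3,4-diol followed by acid hydrolysis of the cyclic orthoacetate, which under stereoelectronic control should leave the acetyl group on the pseudoaxial C3 oxygen and free the equatorial C4 hydroxyl, as is general for cis-diols on six-membered rings.

Step 13
Reactants: 20 methyl 3-O-acetyl-5-O-[(2R)-2-methylbutanoyl]shikimate
Product: 21 methyl (3R,4S,5R)-3-acetoxy-5-{[(2R)-2-methylbutanoyl]oxy}-4-(propanoyloxy)cyclohex-1-ene-1-carboxylate (target)
Conditions: (EtCO)2O (excess), DMAP (cat.), pyridine, CH2Cl2, 0 °C, 20 added last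
Reagents that add atoms: propanoic anhydride, CCC(=O)OC(=O)CC
Why: DMAP-catalysed acylation of the last free hydroxyl with an unhindered anhydride in excess, run cold so that acylation outruns base-induced acetyl migration from O3 to O4.

Compound list

1 | (4R,5R)-2,2-dimethyl-1,3-dioxolane-4,5-dimethanol (2,3-O-isopropylidene-D-threitol) | OC[C@@H](OC1(C)C)[C@H](O1)CO | starting material
2 | monosodium alkoxide of 1 | [Na+].[O-]C[C@@H](OC1(C)C)[C@H](O1)CO | intermediate (not isolated)
3 | [(4R,5R)-5-(tert-butyldimethylsilyloxymethyl)-2,2-dimethyl-1,3-dioxolan-4-yl]methanol | CC(C)(C)[Si](C)(C)OC[C@@H](OC1(C)C)[C@H](O1)CO | intermediate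
4 | methyl (triphenylphosphoranylidene)acetate | COC(=O)C=P(c1ccccc1)(c1ccccc1)c1ccccc1 | starting material
5 | (4S,5R)-5-(tert-butyldimethylsilyloxymethyl)-2,2-dimethyl-1,3-dioxolane-4-carbaldehyde (substituents trans) | CC(C)(C)[Si](C)(C)OC[C@@H](OC1(C)C)[C@H](O1)C=O | intermediate (not isolated)
6 | methyl (E)-3-[(4R,5R)-5-(tert-butyldimethylsilyloxymethyl)-2,2-dimethyl-1,3-dioxolan-4-yl]prop-2-enoate | CC(C)(C)[Si](C)(C)OC[C@@H](OC1(C)C)[C@H](O1)/C=C/C(=O)OC | intermediate
7 | methyl 3-[(4R,5R)-5-(tert-butyldimethylsilyloxymethyl)-2,2-dimethyl-1,3-dioxolan-4-yl]propanoate | CC(C)(C)[Si](C)(C)OC[C@@H](OC1(C)C)[C@H](O1)CCC(=O)OC | intermediate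
8 | lithium enolate of 7 (enolate geometry not defined) | CC(C)(C)[Si](C)(C)OC[C@@H](OC1(C)C)[C@H](O1)CC=C(O[Li])OC | intermediate (not isolated)
9 | methyl 2-formyl-3-[(4R,5R)-5-(tert-butyldimethylsilyloxymethyl)-2,2-dimethyl-1,3-dioxolan-4-yl]propanoate (in equilibrium with its hydroxymethylene enol; α-carbon not defined) | CC(C)(C)[Si](C)(C)OC[C@@H](OC1(C)C)[C@H](O1)CC(C=O)C(=O)OC | intermediate
10 | methyl (E)-2-{[(4R,5R)-5-(tert-butyldimethylsilyloxymethyl)-2,2-dimethyl-1,3-dioxolan-4-yl]methyl}-3-(trifluoromethanesulfonyloxy)prop-2-enoate (OTf cis to the CH2 tether) | CC(C)(C)[Si](C)(C)OC[C@@H](OC1(C)C)[C@H](O1)C/C(C(=O)OC)=C\OS(=O)(=O)C(F)(F)F | intermediate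
11 | methyl (E)-2-{[(4R,5R)-5-(hydroxymethyl)-2,2-dimethyl-1,3-dioxolan-4-yl]methyl}-3-(trifluoromethanesulfonyloxy)prop-2-enoate | OC[C@@H](OC1(C)C)[C@H](O1)C/C(C(=O)OC)=C\OS(=O)(=O)C(F)(F)F | intermediate
12 | methyl (E)-2-{[(4R,5S)-5-formyl-2,2-dimethyl-1,3-dioxolan-4-yl]methyl}-3-(trifluoromethanesulfonyloxy)prop-2-enoate (formyl and CH2 trans on the dioxolane) | O=C[C@@H](OC1(C)C)[C@H](O1)C/C(C(=O)OC)=C\OS(=O)(=O)C(F)(F)F | intermediate
13 | alkenylchromium dichloride from 12 (CrCl2 group in place of OTf, geometry retained) | O=C[C@@H](OC1(C)C)[C@H](O1)C/C(C(=O)OC)=C\[Cr](Cl)Cl | intermediate (not isolated)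
14 | methyl 4,5-O-isopropylidene shikimate: methyl (3R,4R,5R)-3-hydroxy-4,5-(isopropylidenedioxy)cyclohex-1-ene-1-carboxylate, trans-fused, C3–OH cis to C4–O (spatially as in shikimic acid; the C4 descriptor is R only because the acetal oxygen raises the rank of C5) | CC1(C)O[C@@H]2[C@H](O)C=C(C(=O)OC)C[C@H]2O1 | intermediate
15 | methyl 3,4-O-isopropylidene shikimate: methyl (3aR,7R,7aS)-7-hydroxy-2,2-dimethyl-3a,6,7,7a-tetrahydro-1,3-benzodioxole-5-carboxylate | CC1(C)O[C@@H]2[C@H](O1)C=C(C(=O)OC)C[C@H]2O | intermediate
16 | (R)-2-methylbutanoic acid | CC[C@@H](C)C(=O)O | starting material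
17 | methyl 3,4-O-isopropylidene-5-O-[(2R)-2-methylbutanoyl]shikimate | CC1(C)O[C@@H]2[C@H](O1)C=C(C(=O)OC)C[C@H]2OC(=O)[C@H](C)CC | intermediate
18 | methyl 5-O-[(2R)-2-methylbutanoyl]shikimate (3,4-diol; C3–OH cis to C4–OH, C5 ester trans to C4–OH) | O[C@@H]1[C@H](O)C=C(C(=O)OC)C[C@H]1OC(=O)[C@H](C)CC | intermediate
19 | cyclic 3,4-O-(1-methoxyethylidene) orthoacetate of 18 (both epimers at the orthoester carbon) | COC1(C)O[C@@H]2[C@H](O1)C=C(C(=O)OC)C[C@H]2OC(=O)[C@H](C)CC | intermediate (not isolated)
20 | methyl 3-O-acetyl-5-O-[(2R)-2-methylbutanoyl]shikimate: methyl (3R,4S,5R)-3-acetoxy-4-hydroxy-5-{[(2R)-2-methylbutanoyl]oxy}cyclohex-1-ene-1-carboxylate | O[C@@H]1[C@H](OC(C)=O)C=C(C(=O)OC)C[C@H]1OC(=O)[C@H](C)CC | intermediate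
21 | methyl (3R,4S,5R)-3-acetoxy-5-{[(2R)-2-methylbutanoyl]oxy}-4-(propanoyloxy)cyclohex-1-ene-1-carboxylate (CNP0403577.1) | CCC(=O)O[C@@H]1[C@H](OC(C)=O)C=C(C(=O)OC)C[C@H]1OC(=O)[C@H](C)CC | target

Total step count: 13. Longest linear sequence: 13 steps (1 to 21); 4 and 16 enter as purchased building blocks.

Steps most likely to fail

Step 8. The process at risk is insufficient facial discrimination when C2 adds to the aldehyde, so that the C3 epimer accompanies or replaces 14. The fallback sets out from 12 and keeps the cyclisation, but sets C3 by inversion instead of substrate control. The epimer, methyl 3-epi-4,5-O-isopropylidene shikimate F1, would be separated and submitted to a Mitsunobu reaction (4-nitrobenzoic acid, PPh3, DIAD, THF, 0 °C). This should give the inverted ester methyl 4,5-O-isopropylidene-3-O-(4-nitrobenzoyl)shikimate F2; SN2′ attack would have to occur at the fully substituted C1 and is not expected. Methanolysis (K2CO3, MeOH, 0 °C) then releases 14, where the route is rejoined.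

Step 5. The process at risk is loss of geometric control in the O-sulfonylation, giving the Z triflate, which cannot cyclise. The fallback sets out from 9 and builds the alkenyl electrophile by elimination instead of enolate trapping. Deformylative methylenation (aq. HCHO, K2CO3, THF) should give the α-methylene ester methyl 2-{[(4R,5R)-5-(tert-butyldimethylsilyloxymethyl)-2,2-dimethyl-1,3-dioxolan-4-yl]methyl}prop-2-enoate F3. Bromine addition (Br2, CH2Cl2, 0 °C) gives the 2,3-dibromide F4, and DBU-induced dehydrobromination the (E)-β-bromoacrylate F5 with bromine cis to the C6 methylene, the geometry that bromination–dehydrobromination of α-alkyl acrylates is known to favour. Desilylation (HF·pyridine, pyridine, THF) leads to the alcohol F6 and Dess–Martin oxidation to the bromo aldehyde F7. CrCl2 with catalytic NiCl2 in DMF, which also accepts alkenyl bromides, then closes the ring to 14.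

Step 12. The process at risk is wrong-way or unselective opening of the cyclic orthoacetate on the half-chair, or acetyl migration between O3 and O4 during hydrolysis. The fallback sets out from 14, where C3–OH is the only free hydroxyl, and reverses the order of acylation. Acetylation (Ac2O, pyridine, DMAP cat.) gives methyl 3-O-acetyl-4,5-O-isopropylidene shikimate F8. Mild hydrolysis of the strained trans-acetonide (AcOH/H2O 4:1, rt) gives methyl 3-O-acetylshikimate F9. Esterification with 16 (DCC, DMAP cat., CH2Cl2, −20 °C) should then go to C5–OH, because the C4 hydroxyl, flanked by two oxygenated carbons, is the least reactive hydroxyl of shikimates; this delivers 20.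

Further compounds
F1 | step 8 | methyl 3-epi-4,5-O-isopropylidene shikimate (C3–OH trans to C4–O) | CC1(C)O[C@@H]2[C@@H](O)C=C(C(=O)OC)C[C@H]2O1
F2 | step 8 | methyl 4,5-O-isopropylidene-3-O-(4-nitrobenzoyl)shikimate | CC1(C)O[C@@H]2[C@H](OC(=O)c3ccc(cc3)[N+](=O)[O-])C=C(C(=O)OC)C[C@H]2O1
F3 | step 5 | methyl 2-{[(4R,5R)-5-(tert-butyldimethylsilyloxymethyl)-2,2-dimethyl-1,3-dioxolan-4-yl]methyl}prop-2-enoate | CC(C)(C)[Si](C)(C)OC[C@@H](OC1(C)C)[C@H](O1)CC(=C)C(=O)OC
F4 | step 5 | methyl 2,3-dibromo-2-{[(4R,5R)-5-(tert-butyldimethylsilyloxymethyl)-2,2-dimethyl-1,3-dioxolan-4-yl]methyl}propanoate (both epimers at C2) | CC(C)(C)[Si](C)(C)OC[C@@H](OC1(C)C)[C@H](O1)CC(Br)(CBr)C(=O)OC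
F5 | step 5 | methyl (E)-3-bromo-2-{[(4R,5R)-5-(tert-butyldimethylsilyloxymethyl)-2,2-dimethyl-1,3-dioxolan-4-yl]methyl}prop-2-enoate | CC(C)(C)[Si](C)(C)OC[C@@H](OC1(C)C)[C@H](O1)C/C(C(=O)OC)=C\Br
F6 | step 5 | methyl (E)-3-bromo-2-{[(4R,5R)-5-(hydroxymethyl)-2,2-dimethyl-1,3-dioxolan-4-yl]methyl}prop-2-enoate | OC[C@@H](OC1(C)C)[C@H](O1)C/C(C(=O)OC)=C\Br
F7 | step 5 | methyl (E)-3-bromo-2-{[(4R,5S)-5-formyl-2,2-dimethyl-1,3-dioxolan-4-yl]methyl}prop-2-enoate | O=C[C@@H](OC1(C)C)[C@H](O1)C/C(C(=O)OC)=C\Br
F8 | step 12 | methyl 3-O-acetyl-4,5-O-isopropylidene shikimate | CC1(C)O[C@@H]2[C@H](OC(C)=O)C=C(C(=O)OC)C[C@H]2O1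
F9 | step 12 | methyl 3-O-acetylshikimate (4,5-diol) | O[C@@H]1[C@H](OC(C)=O)C=C(C(=O)OC)C[C@H]1O
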